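**Plan**

Numbering: ring C1 (carbinol), C2, C3 (Br), C4 (Cl, Me), C5, C6. Side chain C7 (=CH2), C8, C9, C10 (carbinol), C11 (isopropenyl).
Cuts, in order: C7=CH2 (ketone methylenation), C7–C8 (Grignard addition to a C7 aldehyde), C3–Br/C4–Cl (back through a C1–O–C4 bromoether to a C3=C4 alkene), then ring bond C1–C2.
Enabling feature: in the six-membered carbocycle, bond C1–C2 ends on the allylic carbon of C3=C4, and C1 carries both an oxygen and the carboxyl-level carbon C7. The ring is therefore a γ,δ-unsaturated α-oxy acid, the retron of an ester-enolate [3,3] shift whose allylic C–O bond sits on C4.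
Undoing that shift ties C4 to the carboxyl oxygen and gives a 3-silyloxy-6-methyl-6-vinyl δ-lactone, whose carbinol carbon is that of (S)-linalool.
Forward: linalool is trimmed and rebuilt to the δ-lactone (first ring), the lactone contracts to the cyclohexene (the only ring of the target), a transient oxygen bridge places Br and Cl, and the C8–C11 chain is joined last.
Stereochemistry: C1 by 1,4-chirality transfer from linalool. C3 and C4 by two anti openings of a bromonium ion, both steered by the C1 oxygen. C10 by Sharpless kinetic resolution of the chain alcohol.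

Key step: step 7

Assumption: (S)-(+)-linalool (coriandrol) can be bought in high enantiomeric purity; its ee fixes the ee at C1, since no later step touches that centre.

**Step 1**
Reactants: 1 (S)-(+)-linalool
Product: 3 (5S)-5-ethenyl-5-methyloxolan-2-ol (both anomers), via hydroxy aldehyde 2 (not isolated)
Conditions: O3, CH2Cl2–MeOH, −78 °C, Sudan Red 7B as end-point dye; then Me2S, −78 °C → rt
Reagents that add atoms: ozone [O-][O+]=O
Why: Chemoselective ozonolysis with reductive work-up: the trisubstituted alkene is far more electron-rich than the vinyl group next to the carbinol carbon, the dye signals its consumption, and aldehyde 2 closes onto the tertiary hydroxyl without touching the stereocentre.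

**Step 2**
Reactants: 3 (5S)-5-ethenyl-5-methyloxolan-2-ol; 4 (methoxymethyl)triphenylphosphonium chloride
Product: 6 (3S)-7-methoxy-3-methylhepta-1,6-dien-3-ol (E/Z mixture), via phosphorus ylide 5 (not isolated)
Conditions: 4 (3 equiv), KOtBu (3 equiv), THF, 0 °C; then 3, 0 °C → rt
Reagents that add atoms: none
Why: Wittig olefination of a lactol through its open hydroxy aldehyde form, a standard one-carbon homologation in which excess ylide absorbs the acidic OH and the alkene geometry does not matter because the enol ether is hydrolysed next.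

**Step 3**
Reactants: 6 (3S)-7-methoxy-3-methylhepta-1,6-dien-3-ol
Product: 7 (6S)-6-ethenyl-6-methyloxan-2-ol (both anomers)
Conditions: 0.5 M aq HCl, THF, 0 °C → rt
Reagents that add atoms: water O
Why: Acid-catalysed enol ether hydrolysis: protonation of the electron-rich alkene gives an oxocarbenium ion that water and the tertiary hydroxyl capture to end at the six-membered lactol, while dilute acid is too weak to ionise the tertiary allylic C–O bond.

**Step 4**
Reactants: 7 (6S)-6-ethenyl-6-methyloxan-2-ol
Product: 8 (6S)-6-ethenyl-6-methyloxan-2-one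
Conditions: TPAP (5 mol%), NMO, 4 Å MS, CH2Cl2, rt
Reagents that add atoms: none
Why: Ley–Griffith oxidation of a lactol to the lactone under neutral conditions that leave the vinyl group and the tertiary allylic C–O bond alone.

**Step 5**
Reactants: 8 (6S)-6-ethenyl-6-methyloxan-2-one
Product: 10 (6S)-6-ethenyl-3-hydroxy-6-methyloxan-2-one (both C3 epimers), via potassium enolate 9 (not isolated)
Conditions: KHMDS, THF, −78 °C; 3-phenyl-2-(phenylsulfonyl)oxaziridine, −78 °C; then AcOH
Reagents that add atoms: 3-phenyl-2-(phenylsulfonyl)oxaziridine O=S(=O)(c1ccccc1)N1OC1c1ccccc1; potassium bis(trimethylsilyl)amide C[Si](C)(C)[N-][Si](C)(C)C.[K+] (potassium in 9 only)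
Why: Davis hydroxylation of a lactone enolate by electrophilic oxygen transfer, run at −78 °C so that the enolate does not rearrange; the new C3 centre needs no control because step 7 flattens it again.

**Step 6**
Reactants: 10 (6S)-6-ethenyl-3-hydroxy-6-methyloxan-2-one
Product: 11 (6S)-3-(tert-butyldimethylsilyloxy)-6-ethenyl-6-methyloxan-2-one (both C3 epimers)
Conditions: TBSCl, imidazole, DMF, rt
Reagents that add atoms: tert-butyldimethylsilyl chloride CC(C)(C)[Si](C)(C)Cl
Why: Imidazole-assisted silylation of a secondary alcohol, which masks the hydroxyl as a base-stable group for the coming enolisation.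

**Step 7**
Reactants: 11 (6S)-3-(tert-butyldimethylsilyloxy)-6-ethenyl-6-methyloxan-2-one
Product: 14 (S)-1-(tert-butyldimethylsilyloxy)-4-methylcyclohex-3-ene-1-carboxylic acid, via silyl ketene acetal 12 (not isolated), via trimethylsilyl ester 13 (not isolated)
Conditions: LDA (1.5 equiv), TMSCl–Et3N (internal quench), THF, −78 °C → rt; solvent switch to PhMe, 100 °C; then 1 M HCl, THF, rt
Reagents that add atoms: chlorotrimethylsilane C[Si](C)(C)Cl (silyl group in 12 and 13 only)
Why: LDA removes the C3 proton of either epimer of 11 and TMSCl traps the ring-locked enolate as ketene acetal 12, in which C3=C2–O1–C6–CH=CH2 is a 1,5-diene. On heating, the vinyl group swings over the heterocycle and a concerted suprafacial [3,3] shift through a boat, bicyclo[2.2.2]octane-like transition state joins lactone C3 to the vinyl terminus (target C1–C2), breaks O1–C6 (target C4–O) and leaves the C3=C4 alkene and silyl ester 13, which the acid work-up cleaves to 14. The closest known reaction type is the Ireland–Claisen ring contraction of 6-alkenyl lactone silyl ketene acetals to cycloalkene carboxylic acids, here in its glycolate (α-silyloxy) form. The six-membered carbocycle closes pericyclically, by sigmatropic C–C bond formation between the enolate carbon and the alkene terminus, while the lactone ring opens. The one new stereocentre, quaternary C1, is fixed by the (S) carbinol carbon because the tether lets the vinyl group reach the enolate carbon only on the lactone face it occupies, so (6S)-11 should give (S)-14 whatever the C3 configuration. The step needs O- rather than C-silylation and rearrangement rather than ionisation of the tertiary allylic C–O bond, which the fully substituted enolate carbon, the cold internal quench and the acid-free medium during heating should secure.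

**Step 8**
Reactants: 14 (S)-1-(tert-butyldimethylsilyloxy)-4-methylcyclohex-3-ene-1-carboxylic acid
Product: 15 methyl (S)-1-(tert-butyldimethylsilyloxy)-4-methylcyclohex-3-ene-1-carboxylate
Conditions: MeI, K2CO3, DMF, rt
Reagents that add atoms: iodomethane CI
Why: SN2 O-alkylation of the carboxylate, which is insensitive to crowding at the quaternary α-carbon and turns a strongly nucleophilic carboxyl group into a poor one before the bromonium chemistry.

**Step 9**
Reactants: 15 methyl (S)-1-(tert-butyldimethylsilyloxy)-4-methylcyclohex-3-ene-1-carboxylate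
Product: 16 methyl (S)-1-hydroxy-4-methylcyclohex-3-ene-1-carboxylate
Conditions: TBAF, THF, 0 °C → rt; then sat. aq NH4Cl
Reagents that add atoms: none
Why: Fluoride-induced silyl ether cleavage, eased by the electron-withdrawing ester on the carbinol carbon, with alkene and ester inert.

**Step 10**
Reactants: 16 methyl (S)-1-hydroxy-4-methylcyclohex-3-ene-1-carboxylate
Product: 17 methyl (1S,3R,4R)-3-bromo-4-methyl-7-oxabicyclo[2.2.1]heptane-1-carboxylate (endo bromide)
Conditions: NBS, CH2Cl2, 0 °C → rt, dark
Reagents that add atoms: N-bromosuccinimide O=C1CCC(=O)N1Br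
Why: Intramolecular bromoetherification of a cyclohex-3-enol (the terpinen-4-ol to 1,4-cineole ring closure): only the bromonium ion on the face opposite the C1 hydroxyl can be opened by that hydroxyl, at the tertiary C4 and anti, so oxygen lands on C4 and bromine on C3 anti to the bridge, which sets C3 (R) and C4 (R), while the methyl ester is a much poorer internal nucleophile.

**Step 11**
Reactants: 17 methyl (1S,3R,4R)-3-bromo-4-methyl-7-oxabicyclo[2.2.1]heptane-1-carboxylate
Product: 18 methyl (1S,3R,4R)-3-bromo-4-chloro-1-hydroxy-4-methylcyclohexane-1-carboxylate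
Conditions: TiCl4 (1.5 equiv), CH2Cl2, −78 → −20 °C; then ice-water
Reagents that add atoms: titanium tetrachloride Cl[Ti](Cl)(Cl)Cl
Why: Proposed new method: TiCl4 should chelate the bridging oxygen and the ester carbonyl, the tertiary C4–O bond (nearly antiperiplanar to the endo C3–Br) should ionise with bromine participation while C1–O is shielded by the cation-destabilising ester, and chloride from the titanate should open the bromonium ion at C4 from the face the oxygen has left, so two inversions give net retention (Cl cis to the C1 hydroxyl, trans to Br); the closest known reaction types are the Lewis-acid cleavage of 7-oxabicyclo[2.2.1]heptanes and tertiary ethers to chlorides, and the classical exchange of the oxygen of a trans-β-bromo alcohol for halide with retention through neighbouring-group participation.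

**Step 12**
Reactants: 18 methyl (1S,3R,4R)-3-bromo-4-chloro-1-hydroxy-4-methylcyclohexane-1-carboxylate
Product: 19 methyl (1S,3R,4R)-3-bromo-4-chloro-4-methyl-1-(triethylsilyloxy)cyclohexane-1-carboxylate
Conditions: TESOTf, 2,6-lutidine, CH2Cl2, 0 °C
Reagents that add atoms: triethylsilyl trifluoromethanesulfonate CC[Si](CC)(CC)OS(=O)(=O)C(F)(F)F
Why: Silyl triflate/lutidine silylation, the usual method for hindered tertiary alcohols, under non-nucleophilic conditions that spare the halides; triethylsilyl is chosen so that it leaves under mild conditions at the end.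

**Step 13**
Reactants: 19 methyl (1S,3R,4R)-3-bromo-4-chloro-4-methyl-1-(triethylsilyloxy)cyclohexane-1-carboxylate
Product: 20 (1S,3R,4R)-3-bromo-4-chloro-4-methyl-1-(triethylsilyloxy)cyclohexane-1-carbaldehyde
Conditions: DIBAL-H (1.2 equiv), CH2Cl2, −78 °C; then aq Rochelle salt
Reagents that add atoms: none
Why: Partial DIBAL-H reduction: the aluminium hemiacetal of a hindered α-silyloxy ester persists at −78 °C and releases the aldehyde only on work-up, and alkyl halides are not reduced at this temperature.

**Step 14**
Reactants: 21 3-(tert-butyldimethylsilyloxy)propanal; 22 isopropenylmagnesium bromide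
Product: 23 rac-5-(tert-butyldimethylsilyloxy)-2-methylpent-1-en-3-ol
Conditions: THF, −78 → 0 °C; then sat. aq NH4Cl
Reagents that add atoms: none
Why: Grignard 1,2-addition to an aldehyde, giving the racemic secondary allylic alcohol.

**Step 15**
Reactants: 23 rac-5-(tert-butyldimethylsilyloxy)-2-methylpent-1-en-3-ol
Product: 24 (3R)-5-(tert-butyldimethylsilyloxy)-2-methylpent-1-en-3-ol
Conditions: Ti(OiPr)4 (10 mol%), L-(+)-DIPT (13 mol%), TBHP (0.6 equiv), 4 Å MS, CH2Cl2, −20 °C
Reagents that add atoms: none
Why: Sharpless kinetic resolution: with L-(+)-tartrate the (S)-enantiomer of a secondary allylic alcohol is epoxidised much faster, so running just past half conversion should leave the (R)-alcohol, which sets C10.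

**Step 16**
Reactants: 24 (3R)-5-(tert-butyldimethylsilyloxy)-2-methylpent-1-en-3-ol
Product: 25 (3R)-3,5-bis(tert-butyldimethylsilyloxy)-2-methylpent-1-ene
Conditions: TBSCl, imidazole, DMF, rt
Reagents that add atoms: tert-butyldimethylsilyl chloride CC(C)(C)[Si](C)(C)Cl
Why: Standard imidazole-assisted silylation of a secondary alcohol, without effect on the carbinol configuration.

**Step 17**
Reactants: 25 (3R)-3,5-bis(tert-butyldimethylsilyloxy)-2-methylpent-1-ene
Product: 26 (3R)-3-(tert-butyldimethylsilyloxy)-4-methylpent-4-en-1-ol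
Conditions: CSA (cat.), MeOH–CH2Cl2, 0 °C
Reagents that add atoms: none
Why: Acid-catalysed methanolysis distinguishes silyl ethers by steric access, so the primary one should leave well before the secondary allylic one.

**Step 18**
Reactants: 26 (3R)-3-(tert-butyldimethylsilyloxy)-4-methylpent-4-en-1-ol
Product: 27 (3R)-5-bromo-3-(tert-butyldimethylsilyloxy)-2-methylpent-1-ene
Conditions: CBr4, PPh3, CH2Cl2, 0 °C
Reagents that add atoms: carbon tetrabromide BrC(Br)(Br)Br
Why: Appel bromination by SN2 displacement of the oxyphosphonium ion at the primary carbon under near-neutral conditions that leave the allylic silyl ether untouched.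

**Step 19**
Reactants: 27 (3R)-5-bromo-3-(tert-butyldimethylsilyloxy)-2-methylpent-1-ene; 20 (1S,3R,4R)-3-bromo-4-chloro-4-methyl-1-(triethylsilyloxy)cyclohexane-1-carbaldehyde
Product: 29 (4R)-1-[(1S,3R,4R)-3-bromo-4-chloro-4-methyl-1-(triethylsilyloxy)cyclohexyl]-4-(tert-butyldimethylsilyloxy)-5-methylhex-5-en-1-ol (both C1 epimers), via Grignard reagent 28 (not isolated)
Conditions: 27 (1.8 equiv), Mg, I2 (cat.), THF, 40 °C; then 20, THF, −78 → 0 °C; sat. aq NH4Cl
Reagents that add atoms: magnesium [Mg] (in 28 only)
Why: Grignard formation and 1,2-addition: the aldehyde is by far the most electrophilic site, so the secondary bromide and tertiary chloride are left alone, the cold quench limits silyl migration to the new alkoxide, and the new carbinol configuration is irrelevant because it is oxidised next.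

**Step 20**
Reactants: 29 (4R)-1-[(1S,3R,4R)-3-bromo-4-chloro-4-methyl-1-(triethylsilyloxy)cyclohexyl]-4-(tert-butyldimethylsilyloxy)-5-methylhex-5-en-1-ol
Product: 30 (4R)-1-[(1S,3R,4R)-3-bromo-4-chloro-4-methyl-1-(triethylsilyloxy)cyclohexyl]-4-(tert-butyldimethylsilyloxy)-5-methylhex-5-en-1-one
Conditions: Dess–Martin periodinane, CH2Cl2, 0 °C → rt
Reagents that add atoms: none
Why: Dess–Martin oxidation of a hindered secondary alcohol, mild enough for the silyl ethers, the alkene and both halides.

**Step 21**
Reactants: 30 (4R)-1-[(1S,3R,4R)-3-bromo-4-chloro-4-methyl-1-(triethylsilyloxy)cyclohexyl]-4-(tert-butyldimethylsilyloxy)-5-methylhex-5-en-1-one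
Product: 31 (1S,3R,4R)-3-bromo-1-[(5R)-5-(tert-butyldimethylsilyloxy)-6-methylhepta-1,6-dien-2-yl]-4-chloro-4-methyl-1-(triethylsilyloxy)cyclohexane
Conditions: Tebbe reagent (PhMe solution, 2 equiv), pyridine (cat.), THF, −40 °C → rt; then dilute aq NaOH, 0 °C
Reagents that add atoms: Tebbe reagent C[Al-]1(C)C[Ti]([Cl+]1)(C1C=CC=C1)C1C=CC=C1
Why: Tebbe methylenation: the titanium methylidene adds to the carbonyl by [2+2] cycloaddition and cycloreversion, copes with crowded and enolisable ketones and is non-basic, so loss of HX from the equatorial halides is avoided and any exchange with the isopropenyl CH2 is degenerate.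

**Step 22**
Reactants: 31 (1S,3R,4R)-3-bromo-1-[(5R)-5-(tert-butyldimethylsilyloxy)-6-methylhepta-1,6-dien-2-yl]-4-chloro-4-methyl-1-(triethylsilyloxy)cyclohexane
Product: 32 (1S,3R,4R)-3-bromo-4-chloro-1-[(5R)-5-hydroxy-6-methylhepta-1,6-dien-2-yl]-4-methylcyclohexan-1-ol (CNP0187094.2)
Conditions: HF·pyridine, pyridine, THF, 0 °C → rt
Reagents that add atoms: none
Why: Desilylation with pyridine-buffered HF removes both silyl groups without base (no dehydrohalogenation) and without enough acidity to ionise the allylic alcohols, so the target should emerge with all four stereocentres as set.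

**Compound list**

1 | (S)-(+)-linalool | C=C[C@@](C)(O)CCC=C(C)C | starting material
2 | (4S)-4-hydroxy-4-methylhex-5-enal | C=C[C@@](C)(O)CCC=O | intermediate
3 | (5S)-5-ethenyl-5-methyloxolan-2-ol (both anomers) | C=C[C@@](C)(O1)CCC1O | intermediate
4 | (methoxymethyl)triphenylphosphonium chloride | COC[P+](c1ccccc1)(c1ccccc1)c1ccccc1.[Cl-] | starting material
5 | (methoxymethylidene)triphenylphosphorane | COC=P(c1ccccc1)(c1ccccc1)c1ccccc1 | intermediate
6 | (3S)-7-methoxy-3-methylhepta-1,6-dien-3-ol (E/Z) | C=C[C@@](C)(O)CCC=COC | intermediate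
7 | (6S)-6-ethenyl-6-methyloxan-2-ol (both anomers) | C=C[C@@](C)(O1)CCCC1O | intermediate
8 | (6S)-6-ethenyl-6-methyloxan-2-one | C=C[C@@](C)(O1)CCCC1=O | intermediate
9 | potassium (6S)-6-ethenyl-6-methyl-5,6-dihydro-4H-pyran-2-olate | C=C[C@@](C)(O1)CCC=C1[O-].[K+] | intermediate
10 | (6S)-6-ethenyl-3-hydroxy-6-methyloxan-2-one (both C3 epimers) | C=C[C@@](C)(O1)CCC(O)C1=O | intermediate
11 | (6S)-3-(tert-butyldimethylsilyloxy)-6-ethenyl-6-methyloxan-2-one (both C3 epimers) | O=C1O[C@](C)(C=C)CCC1O[Si](C)(C)C(C)(C)C | intermediate
12 | (6S)-3-(tert-butyldimethylsilyloxy)-6-ethenyl-6-methyl-2-(trimethylsilyloxy)-5,6-dihydro-4H-pyran | C=C[C@@](C)(O1)CCC(O[Si](C)(C)C(C)(C)C)=C1O[Si](C)(C)C | intermediate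
13 | trimethylsilyl (S)-1-(tert-butyldimethylsilyloxy)-4-methylcyclohex-3-ene-1-carboxylate | C[Si](C)(C)OC(=O)[C@]1(O[Si](C)(C)C(C)(C)C)CCC(C)=CC1 | intermediate
14 | (S)-1-(tert-butyldimethylsilyloxy)-4-methylcyclohex-3-ene-1-carboxylic acid | OC(=O)[C@]1(O[Si](C)(C)C(C)(C)C)CCC(C)=CC1 | intermediate
15 | methyl (S)-1-(tert-butyldimethylsilyloxy)-4-methylcyclohex-3-ene-1-carboxylate | COC(=O)[C@]1(O[Si](C)(C)C(C)(C)C)CCC(C)=CC1 | intermediate
16 | methyl (S)-1-hydroxy-4-methylcyclohex-3-ene-1-carboxylate | COC(=O)[C@]1(O)CCC(C)=CC1 | intermediate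
17 | methyl (1S,3R,4R)-3-bromo-4-methyl-7-oxabicyclo[2.2.1]heptane-1-carboxylate | COC(=O)[C@@]12CC[C@@](C)(O1)[C@H](Br)C2 | intermediate
18 | methyl (1S,3R,4R)-3-bromo-4-chloro-1-hydroxy-4-methylcyclohexane-1-carboxylate | COC(=O)[C@]1(O)CC[C@@](C)(Cl)[C@H](Br)C1 | intermediate
19 | methyl (1S,3R,4R)-3-bromo-4-chloro-4-methyl-1-(triethylsilyloxy)cyclohexane-1-carboxylate | COC(=O)[C@]1(O[Si](CC)(CC)CC)CC[C@@](C)(Cl)[C@H](Br)C1 | intermediate
20 | (1S,3R,4R)-3-bromo-4-chloro-4-methyl-1-(triethylsilyloxy)cyclohexane-1-carbaldehyde | O=C[C@]1(O[Si](CC)(CC)CC)CC[C@@](C)(Cl)[C@H](Br)C1 | intermediate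
21 | 3-(tert-butyldimethylsilyloxy)propanal | O=CCCO[Si](C)(C)C(C)(C)C | starting material
22 | isopropenylmagnesium bromide | C=C(C)[Mg]Br | starting material
23 | rac-5-(tert-butyldimethylsilyloxy)-2-methylpent-1-en-3-ol | C=C(C)C(O)CCO[Si](C)(C)C(C)(C)C | intermediate
24 | (3R)-5-(tert-butyldimethylsilyloxy)-2-methylpent-1-en-3-ol | C=C(C)[C@H](O)CCO[Si](C)(C)C(C)(C)C | intermediate
25 | (3R)-3,5-bis(tert-butyldimethylsilyloxy)-2-methylpent-1-ene | C=C(C)[C@H](O[Si](C)(C)C(C)(C)C)CCO[Si](C)(C)C(C)(C)C | intermediate
26 | (3R)-3-(tert-butyldimethylsilyloxy)-4-methylpent-4-en-1-ol | C=C(C)[C@H](O[Si](C)(C)C(C)(C)C)CCO | intermediate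
27 | (3R)-5-bromo-3-(tert-butyldimethylsilyloxy)-2-methylpent-1-ene | C=C(C)[C@H](O[Si](C)(C)C(C)(C)C)CCBr | intermediate
28 | [(3R)-3-(tert-butyldimethylsilyloxy)-4-methylpent-4-en-1-yl]magnesium bromide | C=C(C)[C@H](O[Si](C)(C)C(C)(C)C)CC[Mg]Br | intermediate
29 | (4R)-1-[(1S,3R,4R)-3-bromo-4-chloro-4-methyl-1-(triethylsilyloxy)cyclohexyl]-4-(tert-butyldimethylsilyloxy)-5-methylhex-5-en-1-ol (both C1 epimers) | C=C(C)[C@H](O[Si](C)(C)C(C)(C)C)CCC(O)[C@]1(O[Si](CC)(CC)CC)CC[C@@](C)(Cl)[C@H](Br)C1 | intermediate
30 | (4R)-1-[(1S,3R,4R)-3-bromo-4-chloro-4-methyl-1-(triethylsilyloxy)cyclohexyl]-4-(tert-butyldimethylsilyloxy)-5-methylhex-5-en-1-one | C=C(C)[C@H](O[Si](C)(C)C(C)(C)C)CCC(=O)[C@]1(O[Si](CC)(CC)CC)CC[C@@](C)(Cl)[C@H](Br)C1 | intermediate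
31 | (1S,3R,4R)-3-bromo-1-[(5R)-5-(tert-butyldimethylsilyloxy)-6-methylhepta-1,6-dien-2-yl]-4-chloro-4-methyl-1-(triethylsilyloxy)cyclohexane | C=C(C)[C@H](O[Si](C)(C)C(C)(C)C)CCC(=C)[C@]1(O[Si](CC)(CC)CC)CC[C@@](C)(Cl)[C@H](Br)C1 | intermediate
32 | (1S,3R,4R)-3-bromo-4-chloro-1-[(5R)-5-hydroxy-6-methylhepta-1,6-dien-2-yl]-4-methylcyclohexan-1-ol (CNP0187094.2) | C=C(C)[C@H](O)CCC(=C)[C@]1(O)CC[C@@](C)(Cl)[C@H](Br)C1 | target

**Step count**

Total step count: 22.
Longest linear sequence: 17 (steps 1–13 and 19–22).

**Steps most likely to fail**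

**Step 11 (ether opening).**
- Risk: ionisation of the C4–O bond may end in proton loss from the cation, or in return of the bromonium ion to the alkene, instead of chloride capture.
- Fallback: this drops the ether detour and uses known chemistry. It sets out from 16.
- 16 is treated with a preformed bromine chloride source (tetrabutylammonium dichlorobromate, CH2Cl2, −78 → 0 °C). This is an established anti, Markovnikov bromochlorination of trisubstituted alkenes.
- It should give 18 together with its C3,C4-diastereomer, methyl (1S,3S,4S)-3-bromo-4-chloro-1-hydroxy-4-methylcyclohexane-1-carboxylate F1.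
- Facial control is given up. The two adducts are separated by chromatography, and the route is rejoined at 18.

**Step 10 (bromoetherification).**
- Risk: the hydroxyl may be outrun by the ester carbonyl on the other ring face or by external capture of the bromonium ion. Facial control would then be lost, and the strained bridge may close slowly.
- Fallback: this delivers oxygen first, sets out from 16 and returns at 18.
- Hydroxyl-directed epoxidation (VO(acac)2, TBHP, CH2Cl2) should give the epoxide cis to the C1 hydroxyl, methyl (1S,3S,6R)-3-hydroxy-6-methyl-7-oxabicyclo[4.1.0]heptane-3-carboxylate F2.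
- SN2 opening at the secondary carbon with Li2NiBr4 (THF, 0 °C) places bromine on C3 with inversion and frees the tertiary C4 alcohol, giving methyl (1S,3R,4R)-3-bromo-1,4-dihydroxy-4-methylcyclohexane-1-carboxylate F3.
- Concentrated HCl in CH2Cl2 then exchanges the C4 hydroxyl for chloride with retention through the bromonium ion. The C1 hydroxyl stays inert because its cation would sit next to the ester. The product is 18.

**Step 21 (methylenation).**
- Risk: the carbonyl lies between a fully substituted silyloxy carbon and a chain, so attack of the titanium carbene may be slow. The aluminium Lewis acid may then erode the silyl ethers or the tertiary chloride.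
- Fallback: this replaces the carbene transfer by a Peterson addition–elimination, sets out from 30 and returns at 32.
- Me3SiCH2Li with anhydrous CeCl3 (THF, −78 °C) should add to the ketone to give (5R)-2-[(1S,3R,4R)-3-bromo-4-chloro-4-methyl-1-(triethylsilyloxy)cyclohexyl]-5-(tert-butyldimethylsilyloxy)-6-methyl-1-(trimethylsilyl)hept-6-en-2-ol F4.
- HF·pyridine in THF should then bring about the acid-type Peterson elimination and remove both silyl ethers in the same flask, giving 32 directly.

**Further compounds**

F1 | step 11 | methyl (1S,3S,4S)-3-bromo-4-chloro-1-hydroxy-4-methylcyclohexane-1-carboxylate | COC(=O)[C@]1(O)CC[C@](C)(Cl)[C@@H](Br)C1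
F2 | step 10 | methyl (1S,3S,6R)-3-hydroxy-6-methyl-7-oxabicyclo[4.1.0]heptane-3-carboxylate | COC(=O)[C@]1(O)CC[C@@]2(C)O[C@H]2C1
F3 | step 10 | methyl (1S,3R,4R)-3-bromo-1,4-dihydroxy-4-methylcyclohexane-1-carboxylate | COC(=O)[C@]1(O)CC[C@@](C)(O)[C@H](Br)C1
F4 | step 21 | (5R)-2-[(1S,3R,4R)-3-bromo-4-chloro-4-methyl-1-(triethylsilyloxy)cyclohexyl]-5-(tert-butyldimethylsilyloxy)-6-methyl-1-(trimethylsilyl)hept-6-en-2-ol (both C2 epimers) | C=C(C)[C@H](O[Si](C)(C)C(C)(C)C)CCC(O)(C[Si](C)(C)C)[C@]1(O[Si](CC)(CC)CC)CC[C@@](C)(Cl)[C@H](Br)C1
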